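**Retrosynthetic overview**
1. The target comes from the 2,3,15-triol by site-selective diacetylation. The side chain is built on C9 from an exocyclic 9(11)-methylene: hydroboration sets C9 and α-bromo-ketone alkylation of the borane makes C11–C12; Horner–Wadsworth–Emmons olefination and ester reduction give C13=C14–C15.
2. The cis-2,3-diol comes from osmylation of a C2=C3 alkene anti to the C10 methyl. The ring B Δ7-9-ketone comes from an ene-dione: the C6 oxygen is removed through the C5=C6 enol triflate, and a dissolving-metal 1,6-reduction sets C5–H trans.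
3. The ene-dione comes from a Diels–Alder reaction that makes C1–C10 and C4–C5 together, from 4-methylpenta-1,3-diene (C1–C4 with the gem-dimethyl group) and 2,6-dimethyl-1,4-benzoquinone (all of ring B with the C8 and C10 methyls).
4. Enabling feature: ring A (C1, C2, C3, C4, C5, C10) carries only a cis-2,3-diol, a masked C2=C3 double bond, so it is a cyclohexene retron whose C1–C4 are a 1,3-diene. Ring B has methyls on C8 and C10 flanking C9, the pattern of 2,6-dimethylbenzoquinone with its carbonyls on C9 and C6.
5. Ring order: ring B is bought as the quinone; ring A is closed onto it in the cycloaddition; no other ring is formed.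

Key step: step 1

Assumption: labdane numbering is used; the target is (2S,3R,5S,9R,10S,13E), an ent-labdane with 5-H, 9-H, 2-O and 3-O all anti to the 10-methyl. The (S)-oxazaborolidinium catalyst is assumed to give the (8aR) centre; if the induction is opposite, its (R)-antipode is used with no other change.

**Route**

Step 1
Reactants: 1 2,6-dimethyl-1,4-benzoquinone; 2 4-methylpenta-1,3-diene
Product: 3 (4aS,8aR)-2,5,5,8a-tetramethyl-4a,5,8,8a-tetrahydronaphthalene-1,4-dione (cis-fused)
Conditions: (S)-1-(2-methylphenyl)-3,3-diphenyltetrahydro-1H,3H-pyrrolo[1,2-c][1,3,2]oxazaborole (20 mol %), HNTf2 (20 mol %), 2 (3 equiv), CH2Cl2, −78 → −40 °C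
Reagents that add atoms: none
Why: Diels–Alder reaction: the oxazaborolidinium cation binds the quinone C4 carbonyl (the future C6; the more basic oxygen and the only one with α C–H bonds), so the cycloaddition is concerted but asynchronous, the unsubstituted diene terminus C1 bonding first to the β-carbon C10 and the CMe2 terminus C4 then closing onto C5. The closest known reactions are the chiral oxazaborolidinium-catalysed Diels–Alder reactions of methyl-substituted 1,4-benzoquinones and the Lewis-acid-catalysed additions of 1-substituted butadienes to 2,6-dimethylbenzoquinone, which show this regiochemistry. Ring A is closed by suprafacial [4π+2π] cycloaddition onto the preformed ring B, so the C5–H and the C10 methyl come out cis. The quaternary stereocenter C10 is set by the catalyst, whose aryl group shields one face of the coordinated quinone C=C bond; C5 follows from C10 through the suprafacial addition and is re-set in step 4, so C10 is the only centre the catalyst must control. The step needs regioselectivity (C1 to C10, C4 to C5) and site selectivity: coordination at the unhindered carbonyl, the strain that a bond between CMe2 and the methyl-bearing carbon would cost, and the symmetry of 1 (its two C=C bonds are equivalent) should secure them, and the asynchronous transition state should tolerate the (Z)-methyl group of the diene.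

Step 2
Reactants: 3 cis-fused ene-dione
Product: 5 (8aR)-2,5,5,8a-tetramethyl-1-oxo-1,5,8,8a-tetrahydronaphthalen-4-yl trifluoromethanesulfonate, via potassium dienolate 4 (not isolated)
Conditions: KN(SiMe3)2 (1.1 equiv), THF, −78 °C; PhNTf2, −78 → 0 °C
Reagents that add atoms: N-phenylbis(trifluoromethanesulfonimide) (O=S(=O)(N(c1ccccc1)S(=O)(=O)C(F)(F)F)C(F)(F)F)
Why: Enol triflate formation from a ketone enolate: C5–H is the only α-hydrogen of the ene-dione (C9 is flanked by quaternary C10 and sp2 C8), so enolisation and O-sulfonylation should differentiate the two carbonyls and erase the cis ring-fusion centre.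

Step 3
Reactants: 5 dienyl triflate
Product: 6 (8aR)-2,5,5,8a-tetramethyl-8,8a-dihydronaphthalen-1(5H)-one (5,7-dien-9-one in labdane numbering)
Conditions: Pd(OAc)2 (5 mol %), PPh3 (10 mol %), HCO2H, n-Bu3N, DMF, 60 °C
Reagents that add atoms: none
Why: Palladium-catalysed formate reduction of an enol triflate (oxidative addition to zerovalent palladium, formate exchange, decarboxylation, reductive elimination) should remove the C6 oxygen and leave the linear dienone.

Step 4
Reactants: 6 dienone
Product: 9 (4aR,8aR)-2,5,5,8a-tetramethyl-4a,5,8,8a-tetrahydronaphthalen-1(4H)-one (trans-fused Δ7-9-ketone), via lithium dienolate 7 (not isolated), via deconjugated enone 8 (not isolated)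
Conditions: Li (2.2 equiv), t-BuOH (1 equiv), NH3/THF, −78 °C; NH4Cl; then DBU, CH2Cl2, rt
Reagents that add atoms: none
Why: Dissolving-metal (Birch-type) 1,6-reduction of a linear dienone should protonate the δ-carbon C5 perpendicular to the dienolate plane on the face opposite the adjacent axial C10 methyl, which sets the trans ring fusion; the α-protonated β,γ-enone is then reconjugated by DBU.

Step 5
Reactants: 9 trans-fused enone
Product: 10 (4aR,6R,7S,8aR)-6,7-dihydroxy-2,5,5,8a-tetramethyl-4a,5,6,7,8,8a-hexahydronaphthalen-1(4H)-one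
Conditions: OsO4 (2 mol %), N-methylmorpholine N-oxide (1.5 equiv), acetone/H2O, rt
Reagents that add atoms: N-methylmorpholine N-oxide (C[N+]1([O-])CCOCC1); water (O); OsO4 (O=[Os](=O)(=O)=O, catalytic oxygen carrier)
Why: Catalytic syn-dihydroxylation (Upjohn conditions) should attack only the isolated cis C2=C3 bond (C7=C8 is a deactivated enone) from the face opposite the axial C10 and C4 methyls, giving the cis-diol anti to the C10 methyl.

Step 6
Reactants: 10 diol
Product: 11 acetonide of 10 (2,3-O-isopropylidene in labdane numbering)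
Conditions: 2,2-dimethoxypropane, pyridinium p-toluenesulfonate (cat.), CH2Cl2, rt
Reagents that add atoms: 2,2-dimethoxypropane (COC(C)(C)OC)
Why: Acid-catalysed transketalisation protects the cis-diol as a five-membered acetonide that is stable to the ylide, borane, base and hydride steps that follow.

Step 7
Reactants: 11 acetonide enone
Product: 12 2,3-O-isopropylidene-drima-7,9(11)-diene-2,3-diol (ring stereocenters as in 11)
Conditions: Ph3PCH3Br (4 equiv), KOt-Bu (3.8 equiv), toluene, 90 °C
Reagents that add atoms: methyltriphenylphosphonium bromide (C[P+](c1ccccc1)(c1ccccc1)c1ccccc1.[Br-]), as its ylide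
Why: Wittig methylenation: the small unstabilised ylide should add 1,2 to the hindered C9 carbonyl, which has no α-hydrogen, and give the conjugated 7,9(11)-diene.

Step 8
Reactants: 12 diene
Product: 14 2,3-(isopropylidenedioxy)-14,15-dinorlabd-7-en-13-one (9-H anti to the 10-methyl), via B-alkyl-9-BBN 13 (not isolated)
Conditions: 9-BBN (1.1 equiv), THF, 0 → 50 °C; then bromoacetone, potassium 2,6-di-tert-butylphenoxide, THF, 0 °C → rt
Reagents that add atoms: 9-borabicyclo[3.3.1]nonane (B1C2CCCC1CCC2; boron retained only in 13); bromoacetone (CC(=O)CBr)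
Why: Hydroboration should place boron on the terminal C11 of the exocyclic methylene (9-BBN leaves the trisubstituted C7=C8 bond alone) and deliver hydrogen to C9 on the face opposite the axial C10 methyl, which sets C9; the bromoacetone enolate then adds to boron and 1,2-migration of the primary alkyl group with loss of bromide (α-alkylation of an α-halo ketone by a B-alkyl-9-BBN) forms C11–C12.

Step 9
Reactants: 14 methyl ketone
Product: 15 ethyl (13E)-2,3-(isopropylidenedioxy)labda-7,13-dien-15-oate
Conditions: (EtO)2P(O)CH2CO2Et, NaH, THF, 0 °C → reflux; chromatographic removal of the minor (Z)-isomer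
Reagents that add atoms: triethyl phosphonoacetate (CCOC(=O)CP(=O)(OCC)OCC)
Why: Horner–Wadsworth–Emmons olefination of a methyl ketone should favour the (E)-enoate, with the ester trans to the larger C12 chain.

Step 10
Reactants: 15 (E)-enoate
Product: 16 (13E)-2,3-(isopropylidenedioxy)labda-7,13-dien-15-ol
Conditions: i-Bu2AlH (2.5 equiv), CH2Cl2, −78 °C; aq. KNaC4H4O6
Reagents that add atoms: none
Why: 1,2-Reduction of the α,β-unsaturated ester by i-Bu2AlH should give the allylic alcohol without touching the alkenes or the acetonide.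

Step 11
Reactants: 16 acetonide alcohol
Product: 17 (2S,3R,5S,9R,10S,13E)-labda-7,13-diene-2,3,15-triol
Conditions: AcOH/THF/H2O (3:1:1), 40 °C
Reagents that add atoms: none
Why: Mild acid hydrolysis of the acetonide should release the 2,3-diol; the allylic alcohol and trisubstituted alkenes tolerate dilute acetic acid.

Step 12
Reactants: 17 triol
Product: 18 CNP0254679.1, (2S,3R,5S,9R,10S,13E)-3-hydroxylabda-7,13-diene-2,15-diyl diacetate
Conditions: Ac2O (2.2 equiv), pyridine, CH2Cl2, 0 °C
Reagents that add atoms: acetic anhydride (CC(=O)OC(C)=O)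
Why: Site-selective esterification by steric differentiation: acylation should be fastest at the primary allylic C15–OH and the equatorial C2–OH, while the axial C3–OH, neopentyl to the C4 gem-dimethyl group, stays free.

**Compound list**
1 | 2,6-dimethyl-1,4-benzoquinone | CC1=CC(=O)C=C(C)C1=O | starting material
2 | 4-methylpenta-1,3-diene | CC(C)=CC=C | starting material
3 | (4aS,8aR)-2,5,5,8a-tetramethyl-4a,5,8,8a-tetrahydronaphthalene-1,4-dione (cis-fused) | O=C1C(C)=CC(=O)[C@H]2C(C)(C)C=CC[C@@]12C | intermediate
4 | potassium dienolate of 3 (C5=C6 enolate, not isolated) | [K+].[O-]C1=C2C(C)(C)C=CC[C@@]2(C)C(=O)C(C)=C1 | intermediate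
5 | (8aR)-2,5,5,8a-tetramethyl-1-oxo-1,5,8,8a-tetrahydronaphthalen-4-yl trifluoromethanesulfonate | O=C1C(C)=CC(OS(=O)(=O)C(F)(F)F)=C2C(C)(C)C=CC[C@@]12C | intermediate
6 | (8aR)-2,5,5,8a-tetramethyl-8,8a-dihydronaphthalen-1(5H)-one | O=C1C(C)=CC=C2C(C)(C)C=CC[C@@]12C | intermediate
7 | lithium dienolate (C9 enolate, 5-H anti to the 10-methyl, not isolated) | [Li+].[O-]C1=C(C)C=C[C@@H]2C(C)(C)C=CC[C@@]12C | intermediate
8 | (4aR,8aR)-2,5,5,8a-tetramethyl-4a,5,8,8a-tetrahydronaphthalen-1(2H)-one, C2 epimers (β,γ-enone, not isolated) | O=C1C(C)C=C[C@@H]2C(C)(C)C=CC[C@@]12C | intermediate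
9 | (4aR,8aR)-2,5,5,8a-tetramethyl-4a,5,8,8a-tetrahydronaphthalen-1(4H)-one (trans-fused) | O=C1C(C)=CC[C@@H]2C(C)(C)C=CC[C@@]12C | intermediate
10 | (4aR,6R,7S,8aR)-6,7-dihydroxy-2,5,5,8a-tetramethyl-4a,5,6,7,8,8a-hexahydronaphthalen-1(4H)-one | O=C1C(C)=CC[C@@H]2C(C)(C)[C@@H](O)[C@@H](O)C[C@@]12C | intermediate
11 | acetonide of 10 (cis-dioxolane anti to the angular methyl) | O=C1C(C)=CC[C@@H]2C(C)(C)[C@H]3OC(C)(C)O[C@H]3C[C@@]12C | intermediate
12 | 2,3-O-isopropylidene-drima-7,9(11)-diene-2,3-diol (5-H anti to the 10-methyl; diol cis, anti to the 10-methyl) | C=C1C(C)=CC[C@@H]2C(C)(C)[C@H]3OC(C)(C)O[C@H]3C[C@@]12C | intermediate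
13 | B-(C11-alkyl)-9-BBN from 12 (9-H anti to the 10-methyl, not isolated) | C(B4C5CCCC4CCC5)[C@@H]1C(C)=CC[C@@H]2C(C)(C)[C@H]3OC(C)(C)O[C@H]3C[C@@]12C | intermediate
14 | 2,3-(isopropylidenedioxy)-14,15-dinorlabd-7-en-13-one (ring stereocenters as in the target) | CC(=O)CC[C@@H]1C(C)=CC[C@@H]2C(C)(C)[C@H]3OC(C)(C)O[C@H]3C[C@@]12C | intermediate
15 | ethyl (13E)-2,3-(isopropylidenedioxy)labda-7,13-dien-15-oate | CCOC(=O)/C=C(\C)CC[C@@H]1C(C)=CC[C@@H]2C(C)(C)[C@H]3OC(C)(C)O[C@H]3C[C@@]12C | intermediate
16 | (13E)-2,3-(isopropylidenedioxy)labda-7,13-dien-15-ol | OC/C=C(\C)CC[C@@H]1C(C)=CC[C@@H]2C(C)(C)[C@H]3OC(C)(C)O[C@H]3C[C@@]12C | intermediate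
17 | (2S,3R,5S,9R,10S,13E)-labda-7,13-diene-2,3,15-triol | OC/C=C(\C)CC[C@@H]1C(C)=CC[C@@H]2C(C)(C)[C@@H](O)[C@@H](O)C[C@@]12C | intermediate
18 | CNP0254679.1, (2S,3R,5S,9R,10S,13E)-3-hydroxylabda-7,13-diene-2,15-diyl diacetate | CC(=O)OC/C=C(\C)CC[C@@H]1C(C)=CC[C@@H]2C(C)(C)[C@@H](O)[C@@H](OC(C)=O)C[C@@]12C | target

**Step count and risks**
Total step count: 12. Longest linear sequence: 12 steps (1 → 18).

Most likely to fail:

Step 1. The (Z)-methyl group of 2 disfavours the s-cis conformation, so the catalysed cycloaddition may be too slow to outrun uncatalysed addition (opposite regiochemistry) and acid-induced oligomerisation of the diene; conversion and enantiomeric purity would both suffer. The fallback sets out from 1 and comes back at 6. Mesityl oxide is enolised kinetically (LiN(i-Pr)2, THF, −78 °C; t-BuMe2SiCl) to 2-(tert-butyldimethylsilyloxy)-4-methylpenta-1,3-diene F1, a far more nucleophilic diene of the class for which the oxazaborolidinium-catalysed quinone Diels–Alder reaction is best established. Cycloaddition with 1 under the step 1 catalyst should give the silyl enol ether adduct F2, with the same C1–C10/C4–C5 connectivity and C10 configuration. KN(SiMe3)2/PhNTf2 followed by CsF/PhNTf2 converts the C6 ketone (through its C5 enolate) and the C2 silyl enol ether into the bis(enol triflate) F3. Pd(OAc)2/PPh3/HCO2H/n-Bu3N then removes both triflates and gives 6.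

Step 4. Protonation of the reduced dienone may occur at C7 instead of C5, or at C5 on the methyl-bearing face (cis fusion), or the carbonyl may be over-reduced. The fallback sets out from 3 and comes back at 9. Base equilibration of the acidic C5–H of 3 (DBU, CH2Cl2) should give the trans-fused ene-dione F4. Luche reduction (NaBH4, CeCl3·7H2O, MeOH, −78 °C) of the C6 carbonyl, which is flanked by CH groups and not by the quaternary C10 and the C8 methyl, gives the hydroxy-enone F5. Acetylation (Ac2O, pyridine, DMAP) gives the γ-acetoxy enone F6. SmI2 (THF/MeOH, −78 °C) cleaves the γ-acetoxy group reductively (vinylogous α-deoxygenation), and DBU reconjugation gives 9.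

Step 9. Incomplete (E)-selectivity in the olefination of a methyl ketone would give a geometric mixture that is hard to separate. The fallback sets out from 14 and comes back at 16. Kinetic enolisation of the methyl group (LiN(i-Pr)2, THF, −78 °C) and trapping with ClP(O)(OEt)2 gives the terminal enol phosphate F7, and elimination with more LiN(i-Pr)2 gives the terminal alkyne F8. Zirconium-catalysed syn-carboalumination (Me3Al, Cp2ZrCl2 cat., CH2Cl2, −20 °C, water-accelerated to spare the acetonide) and trapping of the (E)-alkenylalane with paraformaldehyde should give 16 as a single alkene isomer.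

Further compounds
F1 | step 1 | 2-(tert-butyldimethylsilyloxy)-4-methylpenta-1,3-diene | C=C(O[Si](C)(C)C(C)(C)C)C=C(C)C
F2 | step 1 | (4aS,8aR)-7-(tert-butyldimethylsilyloxy)-2,5,5,8a-tetramethyl-4a,5,8,8a-tetrahydronaphthalene-1,4-dione | O=C1C(C)=CC(=O)[C@H]2C(C)(C)C=C(O[Si](C)(C)C(C)(C)C)C[C@@]12C
F3 | step 1 | (8aR)-2,5,5,8a-tetramethyl-1-oxo-1,5,8,8a-tetrahydronaphthalene-4,7-diyl bis(trifluoromethanesulfonate) | O=C1C(C)=CC(OS(=O)(=O)C(F)(F)F)=C2C(C)(C)C=C(OS(=O)(=O)C(F)(F)F)C[C@@]12C
F4 | step 4 | (4aR,8aR)-2,5,5,8a-tetramethyl-4a,5,8,8a-tetrahydronaphthalene-1,4-dione (trans-fused) | O=C1C(C)=CC(=O)[C@@H]2C(C)(C)C=CC[C@@]12C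
F5 | step 4 | (4aR,8aR)-4-hydroxy-2,5,5,8a-tetramethyl-4a,5,8,8a-tetrahydronaphthalen-1(4H)-one (carbinol configuration immaterial) | O=C1C(C)=CC(O)[C@@H]2C(C)(C)C=CC[C@@]12C
F6 | step 4 | (4aR,8aR)-2,5,5,8a-tetramethyl-1-oxo-1,4,4a,5,8,8a-hexahydronaphthalen-4-yl acetate | O=C1C(C)=CC(OC(C)=O)[C@@H]2C(C)(C)C=CC[C@@]12C
F7 | step 9 | terminal enol diethyl phosphate of 14 | C=C(OP(=O)(OCC)OCC)CC[C@@H]1C(C)=CC[C@@H]2C(C)(C)[C@H]3OC(C)(C)O[C@H]3C[C@@]12C
F8 | step 9 | terminal alkyne from 14 (C11–C12–C≡CH side chain) | C#CCC[C@@H]1C(C)=CC[C@@H]2C(C)(C)[C@H]3OC(C)(C)O[C@H]3C[C@@]12C
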